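Ring numbering: O1, C2 (S, aryl trans to the C3 methyl), C3 (S), C4 (S), C5 (R, aryl cis to the C4 methyl). The target is 2,3-trans, 3,4-trans, 4,5-cis.
Retrosynthesis: the two phenol protecting groups and the hydrogens at C4 and C5 are removed first, which leads back to a 2,3-dihydrofuran. Then O1–C2 and C2–C3 are cut.
Enabling feature: C2 is a benzylic CH whose only ring bonds go to O1 and C3, so it is a one-carbon ArCH unit. The remaining chain O1–C5–C4–C3, with one aryl and both methyls, is the O=C–C=C unit of an aryl tiglyl ketone.
Forward: the enone arm (tiglic acid plus bromosyringol) and the benzylidene arm (syringaldehyde plus tosylhydrazide) are each made in two steps on their own chain. They are joined in a (4+1) annulation that closes the only ring.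
Stereochemistry: C3 comes from a chiral sulfonium ylide, and C2 from ring closure trans to the C3 methyl. C4 and C5 are set together by syn hydrogenation on the face opposite the C2 aryl group.

Key step: step 6

Assumption: the sense of induction of isothiocineole on this enone class is not known, so the (1R,4R,5R) antipode is written. Its mirror image, equally available, is used instead if a pilot run shows the opposite sense at C3.

Step 1
Reactants: 1 tiglic acid
Product: 3 (E)-N-methoxy-N,2-dimethylbut-2-enamide, via tigloyl chloride 2 (not isolated)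
Conditions: (COCl)2, DMF (cat.), CH2Cl2, 0 °C → rt; then MeNH(OMe)·HCl, K2CO3, CH2Cl2–H2O, 0 °C
Reagents that add atoms: N,O-dimethylhydroxylamine hydrochloride, CNOC.Cl
Why: Acid chloride formation followed by Schotten–Baumann amidation is the standard entry to a Weinreb amide and leaves the E-trisubstituted alkene untouched.

Step 2
Reactants: 4 4-bromo-2,6-dimethoxyphenol
Product: 5 2-(benzyloxy)-5-bromo-1,3-dimethoxybenzene
Conditions: BnBr, K2CO3, DMF, 60 °C
Reagents that add atoms: benzyl bromide, BrCc1ccccc1
Why: Williamson ether synthesis on an acidic phenol, with an aryl bromide that is inert to carbonate.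

Step 3
Reactants: 5 2-(benzyloxy)-5-bromo-1,3-dimethoxybenzene; 3 (E)-N-methoxy-N,2-dimethylbut-2-enamide
Product: 7 (E)-1-[4-(benzyloxy)-3,5-dimethoxyphenyl]-2-methylbut-2-en-1-one, via aryllithium 6 (not isolated)
Conditions: n-BuLi, THF, −78 °C; then 3, −78 → 0 °C; 1 M HCl quench
Reagents that add atoms: none
Why: Bromine–lithium exchange followed by Weinreb ketone synthesis stops at the ketone, and the acidic quench ties up the released amine as its salt so that it cannot add to the new enone.

Step 4
Reactants: 8 syringaldehyde
Product: 9 4-(benzyloxy)-3,5-dimethoxybenzaldehyde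
Conditions: BnBr, K2CO3, DMF, 60 °C
Reagents that add atoms: benzyl bromide, BrCc1ccccc1
Why: Williamson ether synthesis, with an aldehyde that has no enolisable position and tolerates the base.

Step 5
Reactants: 9 4-(benzyloxy)-3,5-dimethoxybenzaldehyde; 10 p-toluenesulfonyl hydrazide
Product: 11 (E)-4-(benzyloxy)-3,5-dimethoxybenzaldehyde N-tosylhydrazone
Conditions: MeOH, rt, product collected by filtration
Reagents that add atoms: none
Why: Hydrazone condensation of an aromatic aldehyde is fast and is driven by crystallisation of the E-hydrazone.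

Step 6
Reactants: 7 (E)-1-[4-(benzyloxy)-3,5-dimethoxyphenyl]-2-methylbut-2-en-1-one; 11 tosylhydrazone (2 equiv); 12 (1R,4R,5R)-isothiocineole (1 equiv, released again)
Product: 18 (2S,3S)-2,5-bis[4-(benzyloxy)-3,5-dimethoxyphenyl]-3,4-dimethyl-2,3-dihydrofuran, via hydrazone sodium salt 13 (not isolated), via aryldiazomethane 14 (not isolated), via sulfonium benzylide 15 (not isolated), via betaine enolate 16 (not isolated), via aroylcyclopropane 17 (not isolated)
Conditions: 11, NaOMe, MeOH, rt, evaporate; 7, 12, Rh2(OAc)4 (1 mol %), BnEt3NCl (10 mol %), 1,4-dioxane, 40 °C; filter; Sc(OTf)3 (10 mol %), 2,6-di-tert-butylpyridine (20 mol %), CH2Cl2, 0 °C → rt; Et3N-deactivated silica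
Reagents that add atoms: none
Why: Proposed new method: Bamford–Stevens decomposition of 13 releases 14 slowly, rhodium transfers its benzylidene to 12, and ylide 15 adds through its carbanion to the β-carbon C3 of 7 (bond C2–C3) to give betaine 16. The ring O1–C2–C3–C4–C5 closes when the enolate oxygen displaces the sulfide at C2 (5-exo-tet, bond O1–C2); the competing 3-exo-tet attack of C4 gives 17, whose strained C2–C4 bond lies between a p-alkoxyaryl donor and an aroyl acceptor, so Sc(OTf)3 opens it to a benzylic cation/scandium enolate pair that recloses through oxygen (Cloke–Wilson rearrangement), and both channels end in 18. The closest known reaction types are the chiral-sulfide-mediated cyclopropanation of enones with aryldiazomethanes made in situ, the Lewis-acid Cloke–Wilson rearrangement of donor–acceptor cyclopropyl ketones and the copper-catalysed (4+1) annulation of enones with diazoacetates; their merger into one operation, and any of them on an α,β-dimethyl enone, is unproven. C3 is set in the conjugate addition: the bicyclic sulfide allows one sulfonium configuration and one ylide conformer and shields one ylide face, and the approach that keeps the β-methyl of 7 away from the sulfonium bulk then selects the enone face. C2 is set in the ring closure, trans to the C3 methyl, either by inversion at the sulfonium carbon of 16 or, after ionisation of 17, by closure on the cation face remote from that methyl. The step needs 1,4- over 1,2-addition (secured by the hindered, twisted aryl ketone, at which ylide addition is reversible), ylide formation over free carbene chemistry (secured by a full equivalent of 12) and enone-face selectivity, because C2 is erased on the cyclopropane channel and the enantiopurity of 18 rests on C3 alone.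

Step 7
Reactants: 18 (2S,3S)-2,5-bis[4-(benzyloxy)-3,5-dimethoxyphenyl]-3,4-dimethyl-2,3-dihydrofuran
Product: 19 (2S,3S,4S,5R)-2,5-bis[4-(benzyloxy)-3,5-dimethoxyphenyl]-3,4-dimethyloxolane
Conditions: H2 (5 bar), 5 % Rh/Al2O3, EtOAc, Et3N (trace), rt
Reagents that add atoms: none
Why: Heterogeneous catalytic hydrogenation of a cyclic enol ether delivers both hydrogens to one face, which makes the C4 methyl and the C5 aryl cis by necessity, and the catalyst should bind the face opposite the large C2 aryl group (the usual 2,5-cis outcome for 2-substituted dihydrofurans), giving 4S and 5R, while rhodium on a basic support causes little hydrogenolysis or double-bond migration.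

Step 8
Reactants: 19 (2S,3S,4S,5R)-2,5-bis[4-(benzyloxy)-3,5-dimethoxyphenyl]-3,4-dimethyloxolane
Product: 20 4,4'-[(2S,3S,4S,5R)-3,4-dimethyloxolane-2,5-diyl]bis(2,6-dimethoxyphenol), the target
Conditions: H2 (1 atm), 10 % Pd/C, EtOAc–EtOH, rt, stopped after uptake of 2 equiv
Reagents that add atoms: none
Why: Hydrogenolysis of aryl benzyl ethers over Pd/C under neutral conditions is faster than cleavage of the ring benzylic C–O bonds, is the customary last step for phenolic 2,5-diaryloxolane lignans, and touches no stereocentre.

Compound list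
1 | tiglic acid | C/C=C(\C)C(=O)O | starting material
2 | tigloyl chloride | C/C=C(\C)C(=O)Cl | intermediate
3 | (E)-N-methoxy-N,2-dimethylbut-2-enamide | C/C=C(\C)C(=O)N(C)OC | intermediate
4 | 4-bromo-2,6-dimethoxyphenol | COc1cc(Br)cc(OC)c1O | starting material
5 | 2-(benzyloxy)-5-bromo-1,3-dimethoxybenzene | COc1cc(Br)cc(OC)c1OCc1ccccc1 | intermediate
6 | [4-(benzyloxy)-3,5-dimethoxyphenyl]lithium | [Li]c1cc(OC)c(OCc2ccccc2)c(OC)c1 | intermediate
7 | (E)-1-[4-(benzyloxy)-3,5-dimethoxyphenyl]-2-methylbut-2-en-1-one | C/C=C(\C)C(=O)c1cc(OC)c(OCc2ccccc2)c(OC)c1 | intermediate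
8 | syringaldehyde | COc1cc(C=O)cc(OC)c1O | starting material
9 | 4-(benzyloxy)-3,5-dimethoxybenzaldehyde | COc1cc(C=O)cc(OC)c1OCc1ccccc1 | intermediate
10 | p-toluenesulfonyl hydrazide | Cc1ccc(S(=O)(=O)NN)cc1 | starting material
11 | (E)-4-(benzyloxy)-3,5-dimethoxybenzaldehyde N-tosylhydrazone | COc1cc(/C=N/NS(=O)(=O)c2ccc(C)cc2)cc(OC)c1OCc1ccccc1 | intermediate
12 | (1R,4R,5R)-4,7,7-trimethyl-6-thiabicyclo[3.2.1]octane (isothiocineole) | C[C@@H]1CC[C@@H]2C[C@H]1SC2(C)C | starting material
13 | sodium salt of tosylhydrazone 11 | COc1cc(/C=N/[N-]S(=O)(=O)c2ccc(C)cc2)cc(OC)c1OCc1ccccc1.[Na+] | intermediate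
14 | 2-(benzyloxy)-5-(diazomethyl)-1,3-dimethoxybenzene | COc1cc(C=[N+]=[N-])cc(OC)c1OCc1ccccc1 | intermediate
15 | isothiocineole S-[4-(benzyloxy)-3,5-dimethoxybenzylide], benzylide on the exo lone pair of sulfur | COc1cc([CH-][S@@+]2[C@@H]3C[C@@H](CC[C@H]3C)C2(C)C)cc(OC)c1OCc1ccccc1 | intermediate
16 | betaine from 15 and 7: sulfonium at C2, 3S methyl, O1–C5=C4 enolate drawn with oxygen cis to C3 | COc1cc([C@@H]([C@@H](C)/C(C)=C(\[O-])c2cc(OC)c(OCc3ccccc3)c(OC)c2)[S@@+]2[C@@H]3C[C@@H](CC[C@H]3C)C2(C)C)cc(OC)c1OCc1ccccc1 | intermediate
17 | [4-(benzyloxy)-3,5-dimethoxyphenyl]{(1S,2S,3R)-2-[4-(benzyloxy)-3,5-dimethoxyphenyl]-1,3-dimethylcyclopropyl}methanone (methyls cis, aryl trans to both; its epimer at the aryl-bearing carbon converges on the same product) | COc1cc([C@H]2[C@@](C)(C(=O)c3cc(OC)c(OCc4ccccc4)c(OC)c3)[C@@H]2C)cc(OC)c1OCc1ccccc1 | intermediate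
18 | (2S,3S)-2,5-bis[4-(benzyloxy)-3,5-dimethoxyphenyl]-3,4-dimethyl-2,3-dihydrofuran | COc1cc([C@H]2OC(c3cc(OC)c(OCc4ccccc4)c(OC)c3)=C(C)[C@@H]2C)cc(OC)c1OCc1ccccc1 | intermediate
19 | (2S,3S,4S,5R)-2,5-bis[4-(benzyloxy)-3,5-dimethoxyphenyl]-3,4-dimethyloxolane | COc1cc([C@H]2O[C@@H](c3cc(OC)c(OCc4ccccc4)c(OC)c3)[C@@H](C)[C@@H]2C)cc(OC)c1OCc1ccccc1 | intermediate
20 | 4,4'-[(2S,3S,4S,5R)-3,4-dimethyloxolane-2,5-diyl]bis(2,6-dimethoxyphenol) | COc1cc([C@H]2O[C@@H](c3cc(OC)c(O)c(OC)c3)[C@@H](C)[C@@H]2C)cc(OC)c1O | target

Total step count: 8.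
Longest linear sequence: 5 steps (4 → 5 → 7 → 18 → 19 → 20). The arms from 1 and from 8 are equally long.

Steps most likely to fail

**Step 6.**
- Conjugate addition to the α,β-dimethyl enone may be too slow, so that the ylide decays and the diazo compound dimerises.
- Incomplete selection of the enone face would leak into the mirror-image series once C2 is reset. Recrystallisation of 18 or 19 is the planned way to raise the enantiopurity.
- The fallback uses known chemistry only, sets out from aldehyde 9 and comes back at 18. Brown crotylboration of 9 with the (E)-crotylborane made from (−)-Ipc2BOMe (THF, −78 °C, then NaOH/H2O2) should give the anti homoallylic alcohol F1. Hydroboration with 9-BBN and oxidation gives the 1,4-diol F2. TEMPO/PhI(OAc)2 oxidises the primary alcohol and closes the trans lactone F3. LiHMDS/MeI methylates the enolate anti to the ring methyl and gives the all-trans dimethyl lactone F4. Aryllithium 6, made from 5 as in step 3, adds once at −78 °C to give the hemiketal F5. PPTS with molecular sieves in toluene then removes water to give 18.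

**Step 7.**
- The face that has to be hydrogenated carries the allylic C3 methyl, so facial selectivity may be poor.
- Uptake at the tetrasubstituted alkene may be slow enough for arene saturation or double-bond migration to set in.
- Ionic reduction with a silane and acid is deliberately not used. Hydride capture of the derived 3,4-trans oxocarbenium ion follows the inside-attack mode and would place the C5 aryl trans to the C4 methyl.

**Step 8.**
- Hydrogenolysis of the ring benzylic C–O bonds may compete with cleavage of the benzyl ethers, especially once the free phenols are formed.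
- The fallback sets out from 19 and comes back at 20. It replaces reduction by Lewis-acid-assisted benzyl transfer: BCl3 with pentamethylbenzene as cation scavenger in CH2Cl2 at −78 °C, quenched cold with MeOH. No hydrogen or metal surface is present, and the low temperature guards the cis benzylic centre C5 against ionisation.

Further compounds
F1 | step 6 | (1S,2S)-1-[4-(benzyloxy)-3,5-dimethoxyphenyl]-2-methylbut-3-en-1-ol | COc1cc([C@@H](O)[C@@H](C)C=C)cc(OC)c1OCc1ccccc1
F2 | step 6 | (1S,2S)-1-[4-(benzyloxy)-3,5-dimethoxyphenyl]-2-methylbutane-1,4-diol | COc1cc([C@@H](O)[C@@H](C)CCO)cc(OC)c1OCc1ccccc1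
F3 | step 6 | (4S,5S)-5-[4-(benzyloxy)-3,5-dimethoxyphenyl]-4-methyloxolan-2-one | COc1cc([C@H]2OC(=O)C[C@@H]2C)cc(OC)c1OCc1ccccc1
F4 | step 6 | (3S,4S,5S)-5-[4-(benzyloxy)-3,5-dimethoxyphenyl]-3,4-dimethyloxolan-2-one | COc1cc([C@H]2OC(=O)[C@@H](C)[C@@H]2C)cc(OC)c1OCc1ccccc1
F5 | step 6 | (3S,4S,5S)-2,5-bis[4-(benzyloxy)-3,5-dimethoxyphenyl]-3,4-dimethyloxolan-2-ol (anomer mixture) | COc1cc([C@H]2OC(O)(c3cc(OC)c(OCc4ccccc4)c(OC)c3)[C@@H](C)[C@@H]2C)cc(OC)c1OCc1ccccc1
F0 | step 8 | none | none
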